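**Strategy**

Everything rests on disconnecting the bond between C6 of ring A and the lavandulyl CH2 (C1''). A Negishi sp2–sp3 coupling joins two finished, enantioenriched halves in one operation: the (2S)-6-iodoflavanone, with its 5-OH left free, and (S)-lavandulylzinc iodide, so the complete skeleton with both stereocenters appears at once. The step exploits C6 of ring A: it lies between O5 and O7 and ortho to the 5-OH that is hydrogen-bonded to the C4 carbonyl, which makes it the one carbon that takes iodine, while the lavandulyl stereocenter C2'' sits β to zinc and is never touched. The aryl iodide comes from asymmetric arylation of a chromone, the alkyl iodide from an Evans dienolate alkylation.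

Key step: step 10

Remark (assumption): the sense of induction of the pyridine–oxazoline ligand in step 8 is taken from the β-arylation of cyclic enones. For the (S)-ligand this corresponds to 2R on a chromone, so the (R)-ligand is specified; the ligand enantiomer would be exchanged if the opposite sense were found.

**Route**

Step 1
Reactants: 1 (S)-4-benzyl-1,3-oxazolidin-2-one; 2 3-methylbut-2-enoyl chloride
Product: 4 (S)-4-benzyl-3-(3-methylbut-2-enoyl)-1,3-oxazolidin-2-one, via N-lithio oxazolidinone 3 (not isolated)
Conditions: n-BuLi, THF, −78 °C; then 2, −78 to 0 °C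
Reagents that add atoms: none
Why: N-acylation of the lithiated Evans auxiliary by the acid chloride is fast at low temperature, where the acid chloride is not deprotonated to a vinylketene.

Step 2
Reactants: 4 (S)-4-benzyl-3-(3-methylbut-2-enoyl)-1,3-oxazolidin-2-one; 5 1-bromo-3-methylbut-2-ene (prenyl bromide)
Product: 7 (4S)-4-benzyl-3-[(2S)-5-methyl-2-(prop-1-en-2-yl)hex-4-enoyl]-1,3-oxazolidin-2-one, via sodium dienolate 6 (not isolated)
Conditions: NaN(SiMe3)2, THF, −78 °C; then 5, −78 to −30 °C
Reagents that add atoms: none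
Why: Evans alkylation with deconjugation: γ-deprotonation gives the chelated (Z)-dienolate, which is alkylated at the α-carbon on the face opposite the C4 benzyl group, setting the 2S acyl stereocenter and leaving the isopropenyl group.

Step 3
Reactants: 7 (4S)-4-benzyl-3-[(2S)-5-methyl-2-(prop-1-en-2-yl)hex-4-enoyl]-1,3-oxazolidin-2-one
Product: 8 (S)-lavandulol, (2S)-5-methyl-2-(prop-1-en-2-yl)hex-4-en-1-ol
Conditions: LiBH4, MeOH (1 equiv), Et2O, 0 °C; aq. NaOH work-up
Reagents that add atoms: none
Why: Reductive cleavage of the exocyclic imide carbonyl by borohydride releases the primary alcohol and the auxiliary without touching the stereocenter or the two alkenes.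

Step 4
Reactants: 8 (S)-lavandulol
Product: 9 (S)-lavandulyl iodide, (3S)-3-(iodomethyl)-2,6-dimethylhepta-1,5-diene
Conditions: I2, PPh3, imidazole, CH2Cl2, 0 to 25 °C, dark
Reagents that add atoms: iodine, [I][I]
Why: Appel iodination displaces the activated primary oxygen by iodide in an SN2 step at CH2, so the adjacent stereocenter is not involved.

Step 5
Reactants: 10 4-bromo-3-methoxyphenol
Product: 11 (4-bromo-3-methoxyphenoxy)triisopropylsilane
Conditions: i-Pr3SiCl, imidazole, DMF, 25 °C
Reagents that add atoms: chlorotriisopropylsilane, CC(C)[Si](Cl)(C(C)C)C(C)C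
Why: Imidazole-promoted O-silylation of the phenol gives a triisopropylsilyl ether that is stable to organolithium, aqueous and mildly acidic conditions and is removed by fluoride at the end.

Step 6
Reactants: 11 (4-bromo-3-methoxyphenoxy)triisopropylsilane
Product: 14 [2-methoxy-4-(triisopropylsilyloxy)phenyl]boronic acid, via aryllithium 12 (not isolated), via lithium aryltriisopropoxyborate 13 (not isolated)
Conditions: n-BuLi, THF, −78 °C; B(Oi-Pr)3, −78 to 25 °C; aq. NH4Cl/dilute HCl work-up
Reagents that add atoms: triisopropyl borate, CC(C)OB(OC(C)C)OC(C)C; water, O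
Why: Bromine–lithium exchange followed by borylation and hydrolysis is the standard route to an arylboronic acid, and the lithium para to the silyloxy group cannot trigger silyl migration.

Step 7
Reactants: 15 5,7-dihydroxy-4H-chromen-4-one
Product: 16 5-hydroxy-7-(triisopropylsilyloxy)-4H-chromen-4-one
Conditions: i-Pr3SiCl (1.05 equiv), imidazole, DMF, 0 to 25 °C
Reagents that add atoms: chlorotriisopropylsilane, CC(C)[Si](Cl)(C(C)C)C(C)C
Why: Selective O-silylation: the 5-OH is locked in a hydrogen bond to the C4 carbonyl and is unreactive, so only the 7-OH is silylated.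

Step 8
Reactants: 16 5-hydroxy-7-(triisopropylsilyloxy)-4H-chromen-4-one; 14 [2-methoxy-4-(triisopropylsilyloxy)phenyl]boronic acid
Product: 17 (2S)-5-hydroxy-2-[2-methoxy-4-(triisopropylsilyloxy)phenyl]-7-(triisopropylsilyloxy)chroman-4-one
Conditions: Pd(OCOCF3)2 (5 mol%), (R)-4-tert-butyl-2-(pyridin-2-yl)-4,5-dihydrooxazole (6 mol%), NH4PF6 (30 mol%), H2O (5 equiv), ClCH2CH2Cl, 60 °C
Reagents that add atoms: none
Why: Palladium-catalysed asymmetric conjugate addition of an arylboronic acid to a chromone: the aryl group on cationic divalent palladium inserts the C2=C3 bond and the palladium enolate is protonated by water, the tert-butyl group of the pyridine–oxazoline ligand selecting the enone face so that C2 forms as S.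

Step 9
Reactants: 17 (2S)-5-hydroxy-2-[2-methoxy-4-(triisopropylsilyloxy)phenyl]-7-(triisopropylsilyloxy)chroman-4-one
Product: 18 (2S)-5-hydroxy-6-iodo-2-[2-methoxy-4-(triisopropylsilyloxy)phenyl]-7-(triisopropylsilyloxy)chroman-4-one
Conditions: N-iodosuccinimide (1.05 equiv), DMF, 0 to 25 °C, dark
Reagents that add atoms: N-iodosuccinimide, O=C1CCC(=O)N1I
Why: Electrophilic aromatic iodination of a 5-hydroxy-7-oxygenated chromanone goes to C6, the carbon ortho to the chelated 5-OH and flanked by O5 and O7, ahead of C8 and of the less donor-rich ring B, and the neutral conditions leave C2 untouched.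

Step 10
Reactants: 18 (2S)-5-hydroxy-6-iodo-2-[2-methoxy-4-(triisopropylsilyloxy)phenyl]-7-(triisopropylsilyloxy)chroman-4-one; 9 (S)-lavandulyl iodide
Product: 20 (2S)-5-hydroxy-2-[2-methoxy-4-(triisopropylsilyloxy)phenyl]-6-[(2R)-5-methyl-2-(prop-1-en-2-yl)hex-4-en-1-yl]-7-(triisopropylsilyloxy)chroman-4-one, via lavandulylzinc iodide 19 (not isolated)
Conditions: 9, Zn dust (activated with BrCH2CH2Br and Me3SiCl), LiCl, THF, 40 °C; then added slowly to 18, Pd(OAc)2 (3 mol%), SPhos (2-dicyclohexylphosphino-2',6'-dimethoxybiphenyl, 6 mol%), THF, 25 °C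
Reagents that add atoms: none
Why: Zerovalent palladium (formed from Pd(OAc)2 and SPhos) inserts into the C6–I bond of 18, the primary alkyl group of 19 passes from zinc to palladium, and reductive elimination forms the C6–C1'' bond (Negishi coupling). The closest known reaction type is the SPhos-promoted coupling of primary alkylzinc halides with hindered aryl iodides that carry a free phenol. No ring is closed and no stereocenter is formed: C2 is safe because no base is present to open ring C by β-elimination, and C2'' lies β to zinc and keeps its configuration (its descriptor changes from S in 9 to R in 20 only because the CH2–aryl branch now ranks below isopropenyl). The step needs reductive elimination to outrun β-hydride elimination at the allylic C2''–H, which the bulky electron-rich ligand and the two ortho substituents at C6 should favour. It also needs the zinc reagent to survive the 5-OH, which is secured by the low kinetic acidity of this carbonyl-chelated phenol and by the slow addition of 19. Site selectivity is decided in step 9 by the placement of iodine at C6, and the ketone is inert to an alkylzinc halide.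

Step 11
Reactants: 20 (2S)-5-hydroxy-2-[2-methoxy-4-(triisopropylsilyloxy)phenyl]-6-[(2R)-5-methyl-2-(prop-1-en-2-yl)hex-4-en-1-yl]-7-(triisopropylsilyloxy)chroman-4-one
Product: 21 (2S)-5,7-dihydroxy-2-(4-hydroxy-2-methoxyphenyl)-6-[(2R)-5-methyl-2-(prop-1-en-2-yl)hex-4-en-1-yl]chroman-4-one
Conditions: Bu4NF (2.4 equiv), AcOH (2.4 equiv), THF, 0 °C
Reagents that add atoms: none
Why: Fluoride-mediated desilylation of both aryl silyl ethers, buffered with acetic acid so that no phenoxide opens the flavanone ring and no acid cyclises a phenol onto the lavandulyl alkenes.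

**Compound list**

1 | (S)-4-benzyl-1,3-oxazolidin-2-one | O=C1N[C@@H](Cc2ccccc2)CO1 | starting material
2 | 3-methylbut-2-enoyl chloride | CC(C)=CC(Cl)=O | starting material
3 | lithium salt of 1 (N-lithio-(S)-4-benzyl-1,3-oxazolidin-2-one) | [Li+].O=C1[N-][C@@H](Cc2ccccc2)CO1 | intermediate
4 | (S)-4-benzyl-3-(3-methylbut-2-enoyl)-1,3-oxazolidin-2-one | CC(C)=CC(=O)N1[C@@H](Cc2ccccc2)COC1=O | intermediate
5 | 1-bromo-3-methylbut-2-ene (prenyl bromide) | CC(C)=CCBr | starting material
6 | sodium (Z)-dienolate of 4 | [Na+].C=C(C)/C=C(\[O-])N1[C@@H](Cc2ccccc2)COC1=O | intermediate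
7 | (4S)-4-benzyl-3-[(2S)-5-methyl-2-(prop-1-en-2-yl)hex-4-enoyl]-1,3-oxazolidin-2-one | C=C(C)[C@H](CC=C(C)C)C(=O)N1[C@@H](Cc2ccccc2)COC1=O | intermediate
8 | (S)-lavandulol, (2S)-5-methyl-2-(prop-1-en-2-yl)hex-4-en-1-ol | C=C(C)[C@H](CC=C(C)C)CO | intermediate
9 | (S)-lavandulyl iodide, (3S)-3-(iodomethyl)-2,6-dimethylhepta-1,5-diene | C=C(C)[C@H](CC=C(C)C)CI | intermediate
10 | 4-bromo-3-methoxyphenol | COc1cc(O)ccc1Br | starting material
11 | (4-bromo-3-methoxyphenoxy)triisopropylsilane | COc1cc(O[Si](C(C)C)(C(C)C)C(C)C)ccc1Br | intermediate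
12 | [2-methoxy-4-(triisopropylsilyloxy)phenyl]lithium | [Li]c1ccc(O[Si](C(C)C)(C(C)C)C(C)C)cc1OC | intermediate
13 | lithium triisopropoxy[2-methoxy-4-(triisopropylsilyloxy)phenyl]borate | [Li+].COc1cc(O[Si](C(C)C)(C(C)C)C(C)C)ccc1[B-](OC(C)C)(OC(C)C)OC(C)C | intermediate
14 | [2-methoxy-4-(triisopropylsilyloxy)phenyl]boronic acid | COc1cc(O[Si](C(C)C)(C(C)C)C(C)C)ccc1B(O)O | intermediate
15 | 5,7-dihydroxy-4H-chromen-4-one | O=c1ccoc2cc(O)cc(O)c12 | starting material
16 | 5-hydroxy-7-(triisopropylsilyloxy)-4H-chromen-4-one | O=c1ccoc2cc(O[Si](C(C)C)(C(C)C)C(C)C)cc(O)c12 | intermediate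
17 | (2S)-5-hydroxy-2-[2-methoxy-4-(triisopropylsilyloxy)phenyl]-7-(triisopropylsilyloxy)chroman-4-one | O=C1C[C@@H](c2ccc(O[Si](C(C)C)(C(C)C)C(C)C)cc2OC)Oc2cc(O[Si](C(C)C)(C(C)C)C(C)C)cc(O)c21 | intermediate
18 | (2S)-5-hydroxy-6-iodo-2-[2-methoxy-4-(triisopropylsilyloxy)phenyl]-7-(triisopropylsilyloxy)chroman-4-one | O=C1C[C@@H](c2ccc(O[Si](C(C)C)(C(C)C)C(C)C)cc2OC)Oc2cc(O[Si](C(C)C)(C(C)C)C(C)C)c(I)c(O)c21 | intermediate
19 | [(2S)-5-methyl-2-(prop-1-en-2-yl)hex-4-en-1-yl]zinc iodide (lavandulylzinc iodide, LiCl-solvated in THF) | C=C(C)[C@H](CC=C(C)C)C[Zn]I | intermediate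
20 | (2S)-5-hydroxy-2-[2-methoxy-4-(triisopropylsilyloxy)phenyl]-6-[(2R)-5-methyl-2-(prop-1-en-2-yl)hex-4-en-1-yl]-7-(triisopropylsilyloxy)chroman-4-one | C=C(C)[C@H](CC=C(C)C)Cc1c(O[Si](C(C)C)(C(C)C)C(C)C)cc2c(c1O)C(=O)C[C@@H](c1ccc(O[Si](C(C)C)(C(C)C)C(C)C)cc1OC)O2 | intermediate
21 | (2S)-5,7-dihydroxy-2-(4-hydroxy-2-methoxyphenyl)-6-[(2R)-5-methyl-2-(prop-1-en-2-yl)hex-4-en-1-yl]chroman-4-one | C=C(C)[C@H](CC=C(C)C)Cc1c(O)cc2c(c1O)C(=O)C[C@@H](c1ccc(O)cc1OC)O2 | target

**Step count and risks**

Total step count: 11. Longest linear sequence: 6 steps (steps 1, 2, 3, 4, 10, 11; the sequence 5, 6, 8, 9, 10, 11 is equally long).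

The three steps most likely to fail:

Step 10 (key step). The alkylpalladium intermediate may undergo β-hydride elimination at the allylic C2''–H, which loses the alkyl partner as a diene, reduces the C6–I bond and, through re-insertion, could erode the lavandulyl stereocenter. The zinc reagent may also be protonated by the 5-OH, or oxidative addition and transmetalation may be slow at the doubly ortho-substituted C6. Fallback: a nickel-catalysed reductive cross-electrophile coupling that sets out from 18 and 9 and comes back at 20. The two iodides would be combined directly with NiI2, 4,4'-di-tert-butyl-2,2'-bipyridine, Mn powder and NaI in DMA at 40 °C. No organozinc reagent is present to be protonated, the alkyl group reaches nickel as a short-lived primary radical, and reductive elimination from the aryl alkyl nickel species is fast compared with β-hydride elimination. This fallback makes no new compound (F0).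

Step 8. Insertion of the electron-rich, carbonyl-chelated chromone may be slow, so that protodeboronation of the electron-rich ortho-methoxy boronic acid takes over, or the facial selectivity may be poor. Fallback: a copper-catalysed Grignard conjugate addition followed by resolution, which sets out from 11 and 16 and comes back at 17. Magnesium insertion into 11 (Mg turnings, LiCl, THF) would give [2-methoxy-4-(triisopropylsilyloxy)phenyl]magnesium bromide F1. Its conjugate addition to 16 (2.5 equiv, the first equivalent being consumed by the O5–H; CuBr·SMe2 cat., Me3SiCl, THF, −40 °C, mildly acidic work-up) should give racemic 5-hydroxy-2-[2-methoxy-4-(triisopropylsilyloxy)phenyl]-7-(triisopropylsilyloxy)chroman-4-one F2. Preparative chromatography on a chiral stationary phase (supercritical CO2/alcohol) would then separate the enantiomers and deliver 17.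

Step 9. Iodination may compete at C5' of the electron-rich ring B or at C8, or go on to a di-iodide. Fallback: iodinate before ring B exists, setting out from 16 and coming back at 20. N-Iodosuccinimide in DMF should convert 16 into 5-hydroxy-6-iodo-7-(triisopropylsilyloxy)-4H-chromen-4-one F3, where only ring A can react. Negishi coupling of F3 with 19 under the conditions of step 10 would give 5-hydroxy-6-[(2R)-5-methyl-2-(prop-1-en-2-yl)hex-4-en-1-yl]-7-(triisopropylsilyloxy)-4H-chromen-4-one F4. Asymmetric conjugate addition of 14 to F4 under the conditions of step 8 would then give 20 directly, bypassing 17 and 18.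

**Further compounds**

F0 | step 10 | none | none
F1 | step 8 | [2-methoxy-4-(triisopropylsilyloxy)phenyl]magnesium bromide | COc1cc(O[Si](C(C)C)(C(C)C)C(C)C)ccc1[Mg]Br
F2 | step 8 | racemic 5-hydroxy-2-[2-methoxy-4-(triisopropylsilyloxy)phenyl]-7-(triisopropylsilyloxy)chroman-4-one | O=C1CC(c2ccc(O[Si](C(C)C)(C(C)C)C(C)C)cc2OC)Oc2cc(O[Si](C(C)C)(C(C)C)C(C)C)cc(O)c21
F3 | step 9 | 5-hydroxy-6-iodo-7-(triisopropylsilyloxy)-4H-chromen-4-one | O=c1ccoc2cc(O[Si](C(C)C)(C(C)C)C(C)C)c(I)c(O)c12
F4 | step 9 | 5-hydroxy-6-[(2R)-5-methyl-2-(prop-1-en-2-yl)hex-4-en-1-yl]-7-(triisopropylsilyloxy)-4H-chromen-4-one | C=C(C)[C@H](CC=C(C)C)Cc1c(O[Si](C(C)C)(C(C)C)C(C)C)cc2occc(=O)c2c1O
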